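**Plan**

- Germacrane numbering is used: ring C1–C10, lactone oxygen on C6, acrylate carbon C11 on C7, ester on C8, CH2OH C14 on C10 and C15 on C4. The enabling feature is that the lactone carbon C6 is allylic to the ring alkene C4=C5 and adjacent to C7, so the lactone edge C7–C6 plus C5=C4 maps onto a ring 1,3-diene C7=C6–C5=C4 whose π-allyl unit (C6–C5–C4) can be trapped at C6 by a carboxylate.
- Retrosynthesis cuts, in order: the C8–O ester bond (made with inversion) and the two silyl ethers; O–C6 together with C7–C11, giving a ten-membered all-ring-cis trienol and 2-bromoacrylic acid; C6=C7 (ring-closing metathesis); C3–C4 (B-alkyl Suzuki) and C9–C10 (vinyllithium plus epoxide), giving two copies of one bromodiene and (S)-epichlorohydrin.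
- Forward: the acyclic C14 chain is assembled, the ten-membered carbocycle is closed, the γ-lactone is annulated onto it in one palladium-catalysed step, then C8 is inverted and esterified and the silyl groups are removed.
- Stereochemistry: C8 comes from (S)-epichlorohydrin; as a temporary 8S hydroxyl it steers C7 (outer-face addition) and, through syn carbopalladation and anti C–O formation, C6; it is then inverted to 8R by Mitsunobu esterification. C1=C10 and C4=C5 geometry comes from a Z-selective bromo-Wittig reaction and stereoretentive couplings; C6=C7 geometry from ring size.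

Key step: step 8

Remark: the target is read as the trans-fused (6R,7R) lactone with an 8R ester, and both trisubstituted ring alkenes as ring-cis (C2 cis to C9, C3 cis to C6; E by the sequence rule because of the CH2OH groups).

Step 1
Reactants: 1 ethyl (triphenylphosphoranylidene)acetate; 2 acrolein
Product: 4 ethyl (2Z)-2-bromopenta-2,4-dienoate, via bromo ylide 3 (not isolated)
Conditions: NBS, CH2Cl2, −20 °C; then 2, −20 °C to rt
Reagents that add atoms: N-bromosuccinimide, O=C1CCC(=O)N1Br
Why: In this one-pot ylide bromination and Wittig olefination the stabilised α-bromo ylide should place the ester trans to the aldehyde residue, so that bromine ends up cis to the vinyl group (2Z).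

Step 2
Reactants: 4 ethyl (2Z)-2-bromopenta-2,4-dienoate
Product: 5 (2Z)-2-bromopenta-2,4-dien-1-ol
Conditions: i-Bu2AlH (2.2 equiv), CH2Cl2, −78 °C
Reagents that add atoms: none
Why: 1,2-Reduction of the ester by the aluminium hydride at low temperature should leave the vinyl bromide and the diene untouched.

Step 3
Reactants: 5 (2Z)-2-bromopenta-2,4-dien-1-ol
Product: 6 {[(2Z)-2-bromopenta-2,4-dien-1-yl]oxy}(tert-butyl)dimethylsilane
Conditions: TBSCl, imidazole, DMF, 0 °C to rt
Reagents that add atoms: tert-butyldimethylsilyl chloride, CC(C)(C)[Si](C)(C)Cl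
Why: Standard silylation protects the primary alcohol that becomes C14–OH in one copy of 6 and C15–OH in the other.

Step 4
Reactants: 6 {[(2Z)-2-bromopenta-2,4-dien-1-yl]oxy}(tert-butyl)dimethylsilane; 7 (S)-epichlorohydrin
Product: 10 (2S)-2-[(2E)-2-({[tert-butyl(dimethyl)silyl]oxy}methyl)penta-2,4-dien-1-yl]oxirane, via vinyllithium 8 (not isolated), via chlorohydrin 9 (not isolated)
Conditions: t-BuLi (2 equiv), Et2O, −78 °C; BF3·OEt2 then 7, −78 °C; then NaOH, MeOH/H2O, rt
Reagents that add atoms: none
Why: Bromine–lithium exchange with retention of alkene geometry, BF3-promoted opening of the epoxide at its CH2 terminus and Williamson closure of the chlorohydrin should form the C9–C10 bond without touching the epichlorohydrin stereocentre, which becomes C8.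

Step 5
Reactants: 10 (2S)-2-[(2E)-2-({[tert-butyl(dimethyl)silyl]oxy}methyl)penta-2,4-dien-1-yl]oxirane; 6 {[(2Z)-2-bromopenta-2,4-dien-1-yl]oxy}(tert-butyl)dimethylsilane
Product: 12 (2S)-2-[(2E,6E)-2,6-bis({[tert-butyl(dimethyl)silyl]oxy}methyl)nona-2,6,8-trien-1-yl]oxirane, via alkylborane 11 (not isolated)
Conditions: 9-BBN, THF, 0 °C to rt; then 6, Pd(dppf)Cl2 (5 mol %), AsPh3, Cs2CO3, DMF/H2O, rt
Reagents that add atoms: none
Why: Anti-Markovnikov hydroboration of the only monosubstituted alkene followed by B-alkyl Suzuki–Miyaura coupling with retention at the vinyl bromide should form the C3–C4 bond with C3 cis to C6, the epoxide being inert to both reagents.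

Step 6
Reactants: 12 (2S)-2-[(2E,6E)-2,6-bis({[tert-butyl(dimethyl)silyl]oxy}methyl)nona-2,6,8-trien-1-yl]oxirane
Product: 13 (3S,5E,9E)-5,9-bis({[tert-butyl(dimethyl)silyl]oxy}methyl)dodeca-1,5,9,11-tetraen-3-ol
Conditions: Me3S+ I− (4 equiv), n-BuLi, THF, −10 °C to rt
Reagents that add atoms: trimethylsulfonium iodide, C[S+](C)C.[I-]
Why: Excess dimethylsulfonium methylide should open the terminal epoxide at CH2 and the resulting sulfonium should eliminate dimethyl sulfide (one-carbon homologation of an epoxide to an allylic alcohol), leaving C8 unchanged.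

Step 7
Reactants: 13 (3S,5E,9E)-5,9-bis({[tert-butyl(dimethyl)silyl]oxy}methyl)dodeca-1,5,9,11-tetraen-3-ol
Product: 14 (1S,2Z,4E,8E)-5,9-bis({[tert-butyl(dimethyl)silyl]oxy}methyl)cyclodeca-2,4,8-trien-1-ol
Conditions: first-generation Grubbs catalyst RuCl2(=CHPh)(PCy3)2 (10 mol %), CH2Cl2 (1 mM), 40 °C
Reagents that add atoms: none
Why: Ring-closing metathesis of the diene–ene type should join the two monosubstituted alkenes, because this catalyst does not engage the trisubstituted alkenes and the ten-membered ring enforces the cis (Z) C6=C7 bond.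

Step 8
Reactants: 14 (1S,2Z,4E,8E)-5,9-bis({[tert-butyl(dimethyl)silyl]oxy}methyl)cyclodeca-2,4,8-trien-1-ol; 15 2-bromoacrylic acid
Product: 16 (3aR,4S,6E,10E,11aR)-6,10-bis({[tert-butyl(dimethyl)silyl]oxy}methyl)-4-hydroxy-3-methylidene-3a,4,5,8,9,11a-hexahydrocyclodeca[b]furan-2(3H)-one
Conditions: Pd(OAc)2 (10 mol %), 1,1'-bis(diphenylphosphino)ferrocene (12 mol %), K2CO3 (2.5 equiv), 15 (2 equiv, slow addition), DMF, 70 °C
Reagents that add atoms: none
Why: Proposed new method: zerovalent palladium inserts into the C–Br bond of the 2-bromoacrylate, the α-carboxyvinyl-palladium adds syn across C6=C7 with carbon to C7, and the π-allyl palladium over C6–C5–C4 is then attacked at C6 by the tethered carboxylate, which forms the O–C6 bond and frees zerovalent palladium. The closest known reaction type is the Larock heteroannulation of 1,3-dienes with o-iodobenzoic acids or with vinylic halides that carry an OH or NH nucleophile. The γ-lactone closes in the 5-exo mode on the proximal allyl terminus (the seven-membered alternative through the fully substituted C4 is disfavoured). C7 is controlled by the C8 stereocentre: allylic strain holds H8 in the plane of the ring-cis C6=C7 bond and ring carbon C9 on the inner face, so the vinyl-palladium should enter on the outer face next to the C8 hydroxyl (7R, C7–C11 trans to C8–O). C6 is controlled by the anti relationship between palladium and the incoming carboxylate (outer-sphere attack, the reverse of allylic ester ionisation, enforced by the chelating bisphosphine), which after syn carbopalladation of a ring-cis alkene should give the trans-fused 6R lactone, while the C4=C5 geometry is held by the ring. The step needs regioselectivity (carbon to the CH terminus C7 and not to C4), face selectivity and anti C–O formation, secured by the substitution pattern of the diene, the conformation of the ten-membered ring and the ligand respectively.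

Step 9
Reactants: 16 the 8S-hydroxy lactone; 17 isovaleric acid
Product: 18 (3aR,4R,6E,10E,11aR)-6,10-bis({[tert-butyl(dimethyl)silyl]oxy}methyl)-3-methylidene-2-oxo-2,3,3a,4,5,8,9,11a-octahydrocyclodeca[b]furan-4-yl 3-methylbutanoate
Conditions: PPh3, DIAD, toluene, 0 °C to rt
Reagents that add atoms: none
Why: In the Mitsunobu esterification the isovalerate should displace the C8 oxyphosphonium group by SN2, inverting C8 from S to the required R configuration.

Step 10
Reactants: 18 the bis-silyl ether of the target
Product: 19 [(3aR,4R,6E,10E,11aR)-6,10-bis(hydroxymethyl)-3-methylidene-2-oxo-2,3,3a,4,5,8,9,11a-octahydrocyclodeca[b]furan-4-yl] 3-methylbutanoate (CNP0199826.1)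
Conditions: HF·pyridine, pyridine/THF, 0 °C to rt
Reagents that add atoms: none
Why: Buffered fluoride cleavage of the two primary silyl ethers should spare the methylene lactone, the isovalerate and the acid-sensitive 1,5-diene.

**Compound list**

1 | ethyl (triphenylphosphoranylidene)acetate | CCOC(=O)C=P(c1ccccc1)(c1ccccc1)c1ccccc1 | starting material
2 | acrolein (prop-2-enal) | C=CC=O | starting material
3 | ethyl bromo(triphenylphosphoranylidene)acetate | CCOC(=O)C(Br)=P(c1ccccc1)(c1ccccc1)c1ccccc1 | intermediate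
4 | ethyl (2Z)-2-bromopenta-2,4-dienoate (Br cis to the vinyl group) | CCOC(=O)/C(Br)=C/C=C | intermediate
5 | (2Z)-2-bromopenta-2,4-dien-1-ol | OC/C(Br)=C/C=C | intermediate
6 | {[(2Z)-2-bromopenta-2,4-dien-1-yl]oxy}(tert-butyl)dimethylsilane | CC(C)(C)[Si](C)(C)OC/C(Br)=C/C=C | intermediate
7 | (S)-epichlorohydrin, (2S)-2-(chloromethyl)oxirane | ClC[C@@H]1CO1 | starting material
8 | (2E)-1-{[tert-butyl(dimethyl)silyl]oxy}penta-2,4-dien-2-yllithium (Li cis to the vinyl group) | [Li]/C(CO[Si](C)(C)C(C)(C)C)=C\C=C | intermediate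
9 | (2S,4E)-1-chloro-4-({[tert-butyl(dimethyl)silyl]oxy}methyl)hepta-4,6-dien-2-ol | ClC[C@@H](O)C/C(CO[Si](C)(C)C(C)(C)C)=C\C=C | intermediate
10 | (2S)-2-[(2E)-2-({[tert-butyl(dimethyl)silyl]oxy}methyl)penta-2,4-dien-1-yl]oxirane | C=C/C=C(/CO[Si](C)(C)C(C)(C)C)C[C@H]1CO1 | intermediate
11 | 9-{(3E)-4-({[tert-butyl(dimethyl)silyl]oxy}methyl)-5-[(2S)-oxiran-2-yl]pent-3-en-1-yl}-9-borabicyclo[3.3.1]nonane | C(C/C=C(/CO[Si](C)(C)C(C)(C)C)C[C@H]1CO1)B1C2CCCC1CCC2 | intermediate
12 | (2S)-2-[(2E,6E)-2,6-bis({[tert-butyl(dimethyl)silyl]oxy}methyl)nona-2,6,8-trien-1-yl]oxirane | C=C/C=C(/CO[Si](C)(C)C(C)(C)C)CC/C=C(/CO[Si](C)(C)C(C)(C)C)C[C@H]1CO1 | intermediate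
13 | (3S,5E,9E)-5,9-bis({[tert-butyl(dimethyl)silyl]oxy}methyl)dodeca-1,5,9,11-tetraen-3-ol | C=C/C=C(/CO[Si](C)(C)C(C)(C)C)CC/C=C(/CO[Si](C)(C)C(C)(C)C)C[C@H](O)C=C | intermediate
14 | (1S,2Z,4E,8E)-5,9-bis({[tert-butyl(dimethyl)silyl]oxy}methyl)cyclodeca-2,4,8-trien-1-ol (all three ring alkenes ring-cis) | O[C@@H]1/C=C\C=C(\CO[Si](C)(C)C(C)(C)C)CC/C=C(/CO[Si](C)(C)C(C)(C)C)C1 | intermediate
15 | 2-bromoacrylic acid (2-bromoprop-2-enoic acid) | C=C(Br)C(=O)O | starting material
16 | (3aR,4S,6E,10E,11aR)-6,10-bis({[tert-butyl(dimethyl)silyl]oxy}methyl)-4-hydroxy-3-methylidene-3a,4,5,8,9,11a-hexahydrocyclodeca[b]furan-2(3H)-one (6R,7R,8S in germacrane numbering) | C=C1C(=O)O[C@@H]2/C=C(/CO[Si](C)(C)C(C)(C)C)CC/C=C(/CO[Si](C)(C)C(C)(C)C)C[C@H](O)[C@@H]12 | intermediate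
17 | isovaleric acid (3-methylbutanoic acid) | CC(C)CC(=O)O | starting material
18 | (3aR,4R,6E,10E,11aR)-6,10-bis({[tert-butyl(dimethyl)silyl]oxy}methyl)-3-methylidene-2-oxo-2,3,3a,4,5,8,9,11a-octahydrocyclodeca[b]furan-4-yl 3-methylbutanoate | C=C1C(=O)O[C@@H]2/C=C(/CO[Si](C)(C)C(C)(C)C)CC/C=C(/CO[Si](C)(C)C(C)(C)C)C[C@@H](OC(=O)CC(C)C)[C@@H]12 | intermediate
19 | [(3aR,4R,6E,10E,11aR)-6,10-bis(hydroxymethyl)-3-methylidene-2-oxo-2,3,3a,4,5,8,9,11a-octahydrocyclodeca[b]furan-4-yl] 3-methylbutanoate | C=C1C(=O)O[C@@H]2/C=C(/CO)CC/C=C(/CO)C[C@@H](OC(=O)CC(C)C)[C@@H]12 | target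

**Step count and risks**

Total steps: 10. Longest linear sequence: 10 steps (from 1 and 2 to 19; compound 6 is used twice, in steps 4 and 5).

Steps most likely to fail:

1. Step 8 (proposed new method). What may go wrong: sluggish or unselective carbopalladation of the hindered ring diene; self-reaction of the bromoacrylate; inner-sphere C–O formation leading to cis ring fusion; leakage of face selectivity; migration of the lactone acyl group to the free C8 hydroxyl under the basic conditions. The fallback uses known chemistry, sets out from 14 and comes back at 16. Radical atom-transfer addition of iodoacetic acid (Et3B/air, NaHCO3, aqueous ethanol) should add the carboxymethyl radical to C7 on the same outer face, and the allylic iodide formed should be displaced at C6 by the carboxylate to give the methylene-free lactone F1. Aminomethylation of its dianion (lithium diisopropylamide, 3 equiv, then Eschenmoser's salt) should give the Mannich base F2, and quaternisation with MeI followed by NaHCO3-induced elimination should give 16.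

2. Step 7. What may go wrong: oligomerisation by intermolecular metathesis, failure of the strained ten-membered ring to close, or diversion of the ruthenium carbene by the free allylic alcohol (isomerisation to a ketone). The fallback closes the ring at C3–C4 by an intramolecular B-alkyl Suzuki coupling on a chain in which the cis C6=C7 bond is already present; it sets out from 6 and 10 and comes back at 14. Lemieux–Johnson cleavage (OsO4 cat., NaIO4, 2,6-lutidine) of the terminal vinyl group of 6 should give the bromoenal F3, and Stork–Zhao olefination (Ph3P=CHI from the phosphonium iodide and NaN(SiMe3)2, −78 °C) should give the (Z,Z)-iodobromodiene F4. Cleavage of the epoxide of 10 with H5IO6 should give the aldehyde F5. A Nozaki–Hiyama–Kishi coupling (CrCl2, NiCl2 cat., a chiral sulfonamide ligand on chromium) of the iodide of F4 with F5 should give the (S)-allylic alcohol F6. Hydroboration of its terminal vinyl group with 9-BBN should give the alkylborane F7, and Pd(dppf)Cl2/Cs2CO3 at high dilution should close the ring to 14.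

3. Step 9. What may go wrong: elimination or no displacement at the hindered C8 carbinol, or conjugate addition of the phosphine to the methylene lactone. The fallback replaces SN2 inversion by oxidation and face-selective reduction; it sets out from 16 and comes back at 18. Dess–Martin oxidation should give the C8 ketone F8. Luche reduction (NaBH4, CeCl3·7H2O, MeOH, −78 °C), with hydride entering anti to the C7–C11 bond, should give the 8R alcohol F9. Acylation with isovaleric anhydride and DMAP should give 18.

Further compounds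
F1 | step 8 | (3aR,4S,6E,10E,11aR)-6,10-bis({[tert-butyl(dimethyl)silyl]oxy}methyl)-4-hydroxy-3a,4,5,8,9,11a-hexahydrocyclodeca[b]furan-2(3H)-one (16 without the exocyclic methylene) | O=C1O[C@@H]2/C=C(/CO[Si](C)(C)C(C)(C)C)CC/C=C(/CO[Si](C)(C)C(C)(C)C)C[C@H](O)[C@H]2C1
F2 | step 8 | 3-[(dimethylamino)methyl] derivative of F1 (mixture of C3 epimers; 3aR,4S,11aR) | CN(C)CC1C(=O)O[C@@H]2/C=C(/CO[Si](C)(C)C(C)(C)C)CC/C=C(/CO[Si](C)(C)C(C)(C)C)C[C@H](O)[C@@H]12
F3 | step 7 | (2Z)-3-bromo-4-{[tert-butyl(dimethyl)silyl]oxy}but-2-enal | O=C/C=C(\Br)CO[Si](C)(C)C(C)(C)C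
F4 | step 7 | tert-butyl{[(2Z,4Z)-2-bromo-5-iodopenta-2,4-dien-1-yl]oxy}dimethylsilane | I/C=C\C=C(/Br)CO[Si](C)(C)C(C)(C)C
F5 | step 7 | (3E)-3-({[tert-butyl(dimethyl)silyl]oxy}methyl)hexa-3,5-dienal | C=C/C=C(/CO[Si](C)(C)C(C)(C)C)CC=O
F6 | step 7 | (3E,6S,7Z,9Z)-10-bromo-11-{[tert-butyl(dimethyl)silyl]oxy}-4-({[tert-butyl(dimethyl)silyl]oxy}methyl)undeca-1,3,7,9-tetraen-6-ol | C=C/C=C(/CO[Si](C)(C)C(C)(C)C)C[C@H](O)/C=C\C=C(/Br)CO[Si](C)(C)C(C)(C)C
F7 | step 7 | 9-BBN adduct of F6 at its terminal CH2 (B-alkyl-9-borabicyclo[3.3.1]nonane) | C(C/C=C(/CO[Si](C)(C)C(C)(C)C)C[C@H](O)/C=C\C=C(/Br)CO[Si](C)(C)C(C)(C)C)B1C2CCCC1CCC2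
F8 | step 9 | C8 ketone of 16, (3aS,6E,10E,11aR)-6,10-bis({[tert-butyl(dimethyl)silyl]oxy}methyl)-3-methylidene-3a,5,8,9-tetrahydrocyclodeca[b]furan-2,4(3H,11aH)-dione | C=C1C(=O)O[C@@H]2/C=C(/CO[Si](C)(C)C(C)(C)C)CC/C=C(/CO[Si](C)(C)C(C)(C)C)CC(=O)[C@@H]12
F9 | step 9 | C8 epimer of 16, (3aR,4R,6E,10E,11aR)-6,10-bis({[tert-butyl(dimethyl)silyl]oxy}methyl)-4-hydroxy-3-methylidene-3a,4,5,8,9,11a-hexahydrocyclodeca[b]furan-2(3H)-one | C=C1C(=O)O[C@@H]2/C=C(/CO[Si](C)(C)C(C)(C)C)CC/C=C(/CO[Si](C)(C)C(C)(C)C)C[C@@H](O)[C@@H]12
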